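(The rate constants belong to no real substance.)

The target can fall back into starting material and dissolved gas, so I treated it as a trap with a leak.

    starting material → side product (k1 = 0.0503 h⁻¹)
    gas phase ⇌ dissolved gas, rate k2*(csat - [dissolved gas]) (k2 = 0.410 h⁻¹, csat = 200 mM)
    starting material + dissolved gas ⇌ target (K3 = 9.3 M⁻¹, k3 = 0.267 M⁻¹ h⁻¹)
    2 starting material → self-condensation product (k4 = 0.0495 M⁻¹ h⁻¹)

starting material 0.88 M; gas phase 200 mM (held); time 4.0 d

- the target standing at 4.0 d, as a percentage of the starting material charged
- the change that raises the amount of target at 4.0 d, in percent of the starting material charged most ("none" if none brings more than 2 percentage points) (dawn / summer / none)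
- amount of target at 4.0 d, in percent of the starting material charged, after summer

- in percentages every species weighs as the starting material in it: one self-condensation product counts as two
- two of one species on the left: rate k times its square, two consumed each time
- at the start none of the gas is dissolved
- run time (flask): 4.0 d

- dawn: doubling the transfer coefficient of step 2, all else as stated
- summer: doubling the saturation concentration of gas phase, all else as stated

**Capture number.** With [dissolved gas] taken at its saturation value 200 mM, capture of starting material is pseudo-first-order. I set its rate constant against that of the side-product step and called the ratio the capture number: 1.06. It gives the odds that a free starting material enters the target rather than the side product, so on this count a share of 51.5 % does. A target falls back at 0.0287 h⁻¹ and is recaptured at the same odds, so the target drains at 0.0139 h⁻¹. By 4.0 d that leaves 13.5 %.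

**Was it enough?** It was not, since self-condensation starts faster than the side-product step, and the gas starts undissolved. I therefore corrected for self-condensation, setting the two steps against each other with the ratio 1.73; I left capture out of this ratio as a rough allowance for the undissolved gas. Integrating that competition lets a share of 58.0 % survive, which gives 7.85 %. The summer flask, with its saturation concentration doubled, has a capture number of 2.12 and gives 16.3 %. The transfer coefficient stands nowhere in the number, so I chose summer.

**Forecast, run.** The forecast gave 9.3 % and 19.2 %, with summer as its choice: doubling the transfer coefficient “helps only modestly, so summer is best”. My two figures stand lower than its figures. The simulation gave 8.23 % and 17.0 %, and summer won, gaining 8.8 percentage points against 0.82 points for dawn.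

**The leak.** In this flask the target fell from 14.9 % at 2.00 d to 8.23 % at 4.0 d, a reading of 0.0124 h⁻¹ against the drain of 0.0139 h⁻¹. The loss came from the backward run acting together with the side-product step: against 8.23 %, the target stood at 27.9 % with the backward run struck out and at 24.7 % with the side-product step struck out. For the neighbour flask read at 2.5 d, the capture number gives 13.0 %, and that flask held 12.8 %.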